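**Strategy**
Core numbering (hydrindene): C1 = CH–O, C2 = CH–C(=O), C3 = CH2, C3a, C4 (carries the trimethylcyclohexyl ring), C5, C6, C7 (carries CH2O), C7a.
Cuts, in retrosynthetic order: lactone O–C(=O); butyrate; C5–C6 and C7–C7a (acrolein cycloaddition); C3a–C7a with the C5 methylene returned to C7a as a vinyl CH2 (enyne metathesis); C1–C2 (acrolein aldol); C3–C3a (acetylide/oxetane); quaternary carbon–C4 (conjugate addition).
Forward: the trimethylcyclohexane ring is bought as 3-methylcyclohexenone; the cyclopentene closes by enyne metathesis, the cyclohexene by Diels–Alder reaction in the same flask, the β-lactone in the last step.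
Enabling feature: the single alkene, tetrasubstituted C3a=C4, sits in the six-membered ring where a [4+2] addition leaves its double bond. The diene C5=C4–C3a=C7a is therefore the metathesis isomer of an open-chain 1,6-enyne whose alkyne already carries the quaternary carbon, and the cis C1–O/C2–C(=O) pair is a syn aldol of acrolein.
Stereochemistry: quaternary carbon from a copper-catalysed enantioselective conjugate addition; C1 and C2 from an Evans syn aldol; C7a from cycloaddition anti to the C1/C2 substituents; C7 by equilibration of the aldehyde; lactone fusion by retention.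

Key step: step 12

Assumption: the enantiomer of the carbene ligand in step 1 is the one that delivers the (S)-ketone, its sense of induction being taken from the behaviour of this catalyst class with cyclic β-substituted enones.

**Route**

Step 1
Reactants: 1 3-methylcyclohex-2-en-1-one; 2 trimethylsilylacetylene
Product: 4 (3S)-3-methyl-3-[1-(trimethylsilyl)ethenyl]cyclohexan-1-one, via vinylalane 3 (not isolated)
Conditions: 2, i-Bu2AlH, hexanes/THF, 55 °C; then 1, CuCl2·2H2O (cat.), chiral sulfonate-bearing imidazolinium salt (carbene precursor, cat.), THF, −78 → −15 °C; aq. HCl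
Reagents that add atoms: none
Why: Hydroalumination places aluminium on the silyl-bearing alkyne carbon, and copper–carbene-catalysed enantioselective conjugate addition of this 1-silylvinyl group to a β-methyl cyclic enone is an established route to such quaternary centres, the ligand enantiomer fixing the (S) configuration.

Step 2
Reactants: 4 (3S)-3-methyl-3-[1-(trimethylsilyl)ethenyl]cyclohexan-1-one
Product: 5 (3S)-3-(1-iodoethenyl)-3-methylcyclohexan-1-one
Conditions: NIS, MeCN, 0 °C, dark
Reagents that add atoms: N-iodosuccinimide, O=C1CCC(=O)N1I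
Why: Electrophilic ipso-iododesilylation of the vinylsilane exchanges SiMe3 for iodine at the same carbon and leaves the ketone and the quaternary centre untouched.

Step 3
Reactants: 5 (3S)-3-(1-iodoethenyl)-3-methylcyclohexan-1-one
Product: 6 (1S)-1-(1-iodoethenyl)-1,3,3-trimethylcyclohexane
Conditions: Me2Zn, TiCl4, CH2Cl2, −40 °C (gives Me2TiCl2); then 5, −40 → 0 °C
Reagents that add atoms: dimethylzinc, C[Zn]C (its methyl groups are delivered through Me2TiCl2, C[Ti](C)(Cl)Cl, made in the flask)
Why: Reetz geminal dimethylation replaces the carbonyl oxygen by two methyl groups through two successive methyl transfers from titanium, the second to a tertiary carbocation that the electron-poor iodoalkene and the remote quaternary centre should not disturb.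

Step 4
Reactants: 6 (1S)-1-(1-iodoethenyl)-1,3,3-trimethylcyclohexane
Product: 7 (1S)-1-ethynyl-1,3,3-trimethylcyclohexane
Conditions: KOt-Bu, THF, 0 °C → rt; pentane extraction, kept as a titrated solution (volatile)
Reagents that add atoms: none
Why: Anti E2 dehydroiodination of the 2-iodo-1-alkene can only give the terminal alkyne, because the quaternary carbon offers no allylic hydrogen for allene formation.

Step 5
Reactants: 7 (1S)-1-ethynyl-1,3,3-trimethylcyclohexane; 8 oxetane
Product: 10 5-[(1S)-1,3,3-trimethylcyclohexyl]pent-4-yn-1-ol, via lithium acetylide 9 (not isolated)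
Conditions: n-BuLi, THF, −78 °C; then BF3·OEt2, 8, −78 °C; aq. NH4Cl
Reagents that add atoms: none
Why: BF3-promoted ring opening of oxetane by a lithium acetylide is a reliable low-temperature alkynylation that adds C3, C2 and the future lactone carbonyl carbon in one operation.

Step 6
Reactants: 10 5-[(1S)-1,3,3-trimethylcyclohexyl]pent-4-yn-1-ol
Product: 11 5-[(1S)-1,3,3-trimethylcyclohexyl]pent-4-ynoic acid
Conditions: TEMPO (cat.), PhI(OAc)2, MeCN/H2O, rt
Reagents that add atoms: water, O
Why: Oxoammonium-mediated (TEMPO) oxidation in aqueous acetonitrile takes a primary alcohol to the carboxylic acid without touching the alkyne.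

Step 7
Reactants: 11 5-[(1S)-1,3,3-trimethylcyclohexyl]pent-4-ynoic acid; 12 (R)-4-benzyl-1,3-oxazolidin-2-one
Product: 14 (4R)-4-benzyl-3-{5-[(1S)-1,3,3-trimethylcyclohexyl]pent-4-ynoyl}-1,3-oxazolidin-2-one, via mixed pivalic anhydride 13 (not isolated)
Conditions: PivCl, Et3N, THF, −20 °C; then LiCl, 12, −20 °C → rt
Reagents that add atoms: none
Why: N-Acylation of the oxazolidinone through the mixed pivalic anhydride under LiCl/Et3N activation is the standard mild preparation of Evans imides.

Step 8
Reactants: 14 (4R)-4-benzyl-3-{5-[(1S)-1,3,3-trimethylcyclohexyl]pent-4-ynoyl}-1,3-oxazolidin-2-one; 15 acrolein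
Product: 17 (4R)-4-benzyl-3-[(2R,3S)-3-hydroxy-2-{3-[(1S)-1,3,3-trimethylcyclohexyl]prop-2-yn-1-yl}pent-4-enoyl]-1,3-oxazolidin-2-one, via Z boron enolate 16 (not isolated)
Conditions: n-Bu2BOTf, Et3N, CH2Cl2, −78 → 0 °C; 15, −78 → 0 °C; then pH 7 buffer (KH2PO4/K2HPO4), MeOH, 30% H2O2, 0 °C
Reagents that add atoms: none
Why: In the Evans syn aldol reaction the Z dibutylboron enolate reacts through a closed Zimmerman–Traxler chair with the imide dipoles opposed, so acrolein is taken on the enolate face away from the benzyl group and the (2R,3S) syn adduct, carrying C2 and C1 of the core, should result.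

Step 9
Reactants: 17 the syn aldol adduct
Product: 18 (4R)-4-benzyl-3-[(2R,3S)-3-(tert-butyldimethylsilyloxy)-2-{3-[(1S)-1,3,3-trimethylcyclohexyl]prop-2-yn-1-yl}pent-4-enoyl]-1,3-oxazolidin-2-one
Conditions: TBSOTf, 2,6-lutidine, CH2Cl2, −78 → 0 °C
Reagents that add atoms: tert-butyldimethylsilyl trifluoromethanesulfonate, CC(C)(C)[Si](C)(C)OS(=O)(=O)C(F)(F)F
Why: Silylation of the secondary allylic alcohol with the silyl triflate and a hindered base is fast at low temperature and closes off retro-aldol and self-acylation pathways in the next two steps.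

Step 10
Reactants: 18 the silylated imide
Product: 20 (2R,3S)-3-(tert-butyldimethylsilyloxy)-2-{3-[(1S)-1,3,3-trimethylcyclohexyl]prop-2-yn-1-yl}pent-4-enoic acid, via peroxy acid 19 (not isolated)
Conditions: LiOH, 30% H2O2, THF/H2O, 0 °C; then aq. Na2SO3; aq. HCl to pH 3
Reagents that add atoms: hydrogen peroxide, OO (used as lithium hydroperoxide, [Li+].[O-]O)
Why: Hydroperoxide attacks the exocyclic imide carbonyl selectively (Evans LiOOH cleavage) and sulfite then reduces the peracid, so the auxiliary is released without epimerising the α-centre or cleaving the silyl ether.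

Step 11
Reactants: 20 the silyloxy acid
Product: 21 2-(trimethylsilyl)ethyl (2R,3S)-3-(tert-butyldimethylsilyloxy)-2-{3-[(1S)-1,3,3-trimethylcyclohexyl]prop-2-yn-1-yl}pent-4-enoate
Conditions: Me3SiCH2CH2OH, DCC, DMAP (cat.), CH2Cl2, 0 °C → rt
Reagents that add atoms: 2-(trimethylsilyl)ethanol, C[Si](C)(C)CCO
Why: Steglich esterification gives the 2-(trimethylsilyl)ethyl ester, a carboxyl protecting group that tolerates metathesis, Lewis acid, DBU and borohydride and later falls to fluoride together with the TBS ether.

Step 12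
Reactants: 21 the enyne ester; 15 acrolein
Product: 23 2-(trimethylsilyl)ethyl (1S,2R,7R,7aR)-1-(tert-butyldimethylsilyloxy)-7-formyl-4-[(1S)-1,3,3-trimethylcyclohexyl]-2,3,5,6,7,7a-hexahydro-1H-indene-2-carboxylate (endo adduct), via vinylcyclopentene diene 22 (not isolated)
Conditions: second-generation Grubbs catalyst (H2IMes)(PCy3)Cl2Ru=CHPh (cat.), ethylene (1 atm), toluene (dilute), 80 °C; then argon purge, −78 °C, 15, Me2AlCl, −78 → −30 °C; cold aq. HCl work-up
Reagents that add atoms: none
Why: The ruthenium carbene loads onto the terminal vinyl group and adds across the tethered alkyne so that C7a bonds to C3a and the metal moves to C4, ethylene then takes the metal off this hindered carbon and leaves a methylene (C5) there to give diene 22, and acrolein bound to Me2AlCl next adds across C5 and C7a in a concerted, asynchronous [4+2] cycloaddition. The closest known reaction type is ring-closing enyne metathesis of a 1,6-enyne with an internal alkyne followed in the same flask by Diels–Alder trapping of the 1-vinylcycloalkene. The cyclopentene closes in the exo mode of the metathesis (bond C3a–C7a, five-membered ring over the three-atom tether C1–C2–C3) and the cyclohexene closes by the cycloaddition (bonds C5–C6 and C7–C7a), which leaves the tetrasubstituted C3a=C4 alkene with its tertiary alkyl group already attached. C7a is set by approach of acrolein to the diene face opposite the cis silyloxy and ester groups on C1 and C2, and C7 by the endo transition state, which puts the formyl group cis to C1 and is corrected in step 13. The step needs exo-mode metathesis, which the short tether enforces, ortho/para regiochemistry, which follows because the alkyl groups on C7a and C4 put the largest diene coefficient on the unsubstituted C5 where the acrolein β-carbon bonds first, and an accessible s-cis diene, which the tertiary alkyl group on C4 favours by destabilising the s-trans rotamer while the tied-back C3 methylene keeps the cisoid form from being overcrowded.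

Step 13
Reactants: 23 the endo aldehyde
Product: 24 2-(trimethylsilyl)ethyl (1S,2R,7S,7aR)-1-(tert-butyldimethylsilyloxy)-7-formyl-4-[(1S)-1,3,3-trimethylcyclohexyl]-2,3,5,6,7,7a-hexahydro-1H-indene-2-carboxylate
Conditions: DBU, CH2Cl2, rt; the minor C7 epimer is re-submitted
Reagents that add atoms: none
Why: Base-mediated epimerisation through the aldehyde enolate should move the formyl group to the equatorial position trans to the pseudo-equatorial C1 carbon (C7 becomes S), the ester α-hydrogen at C2 being far too weakly acidic for DBU.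

Step 14
Reactants: 24 the trans aldehyde
Product: 25 2-(trimethylsilyl)ethyl (1S,2R,7S,7aR)-1-(tert-butyldimethylsilyloxy)-7-(hydroxymethyl)-4-[(1S)-1,3,3-trimethylcyclohexyl]-2,3,5,6,7,7a-hexahydro-1H-indene-2-carboxylate
Conditions: NaBH4, EtOH/THF, −20 → 0 °C
Reagents that add atoms: none
Why: Chemoselective borohydride reduction of the aldehyde in the presence of the ester proceeds at low temperature and fixes C7 by removing its acidic hydrogen.

Step 15
Reactants: 25 the primary alcohol; 26 butyric anhydride
Product: 27 2-(trimethylsilyl)ethyl (1S,2R,7S,7aR)-7-(butanoyloxymethyl)-1-(tert-butyldimethylsilyloxy)-4-[(1S)-1,3,3-trimethylcyclohexyl]-2,3,5,6,7,7a-hexahydro-1H-indene-2-carboxylate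
Conditions: 26, Et3N, DMAP (cat.), CH2Cl2, 0 °C → rt
Reagents that add atoms: none
Why: DMAP-catalysed acylation of the only free, unhindered primary hydroxyl with the anhydride installs the butyrate.

Step 16
Reactants: 27 the fully protected butyrate
Product: 28 (1S,2R,7S,7aR)-7-(butanoyloxymethyl)-1-hydroxy-4-[(1S)-1,3,3-trimethylcyclohexyl]-2,3,5,6,7,7a-hexahydro-1H-indene-2-carboxylic acid
Conditions: Bu4NF, AcOH (1:1), THF, 0 °C → rt
Reagents that add atoms: none
Why: Fluoride attacks both silicon centres, the 2-(trimethylsilyl)ethyl ester fragmenting to carboxylate, ethylene and Me3SiF, while acetic acid buffering should keep the medium too weakly basic for butyrate migration or β-elimination.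

Step 17
Reactants: 28 the cis β-hydroxy acid
Product: 29 the cis-fused β-lactone (C1–O–C(=O)–C2) of the (1S,2R,7S,7aR)-hydrindene with 7-butanoyloxymethyl and 4-[(1S)-1,3,3-trimethylcyclohexyl] groups
Conditions: BOPCl, Et3N, CH2Cl2, 0 °C → rt
Reagents that add atoms: none
Why: BOPCl activates the carboxyl group and the cis C1 hydroxyl closes the four-membered ring by acyl substitution, a standard lactonisation of cis β-hydroxy acids on five-membered rings that leaves the C1–O bond and hence the configuration at C1 and C2 untouched.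

**Compound list**
1 | 3-methylcyclohex-2-en-1-one | CC1=CC(=O)CCC1 | starting material
2 | trimethylsilylacetylene | C#C[Si](C)(C)C | starting material
3 | diisobutyl[1-(trimethylsilyl)ethenyl]alane | C=C([Si](C)(C)C)[Al](CC(C)C)CC(C)C | intermediate (not isolated)
4 | (3S)-3-methyl-3-[1-(trimethylsilyl)ethenyl]cyclohexan-1-one | C=C([Si](C)(C)C)[C@@]1(C)CCCC(=O)C1 | intermediate
5 | (3S)-3-(1-iodoethenyl)-3-methylcyclohexan-1-one | C=C(I)[C@@]1(C)CCCC(=O)C1 | intermediate
6 | (1S)-1-(1-iodoethenyl)-1,3,3-trimethylcyclohexane | C=C(I)[C@@]1(C)CCCC(C)(C)C1 | intermediate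
7 | (1S)-1-ethynyl-1,3,3-trimethylcyclohexane | C#C[C@@]1(C)CCCC(C)(C)C1 | intermediate
8 | oxetane | C1COC1 | starting material
9 | lithium [(1S)-1,3,3-trimethylcyclohexyl]ethynide | [Li]C#C[C@@]1(C)CCCC(C)(C)C1 | intermediate (not isolated)
10 | 5-[(1S)-1,3,3-trimethylcyclohexyl]pent-4-yn-1-ol | OCCCC#C[C@@]1(C)CCCC(C)(C)C1 | intermediate
11 | 5-[(1S)-1,3,3-trimethylcyclohexyl]pent-4-ynoic acid | OC(=O)CCC#C[C@@]1(C)CCCC(C)(C)C1 | intermediate
12 | (R)-4-benzyl-1,3-oxazolidin-2-one | O=C1N[C@H](Cc2ccccc2)CO1 | starting material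
13 | mixed anhydride of 11 with pivalic acid | CC(C)(C)C(=O)OC(=O)CCC#C[C@@]1(C)CCCC(C)(C)C1 | intermediate (not isolated)
14 | (4R)-4-benzyl-3-{5-[(1S)-1,3,3-trimethylcyclohexyl]pent-4-ynoyl}-1,3-oxazolidin-2-one | O=C(CCC#C[C@@]1(C)CCCC(C)(C)C1)N2[C@H](Cc3ccccc3)COC2=O | intermediate
15 | acrolein | C=CC=O | starting material
16 | (Z)-dibutylboron enolate of 14 | CCCCB(CCCC)O/C(=C\CC#C[C@@]1(C)CCCC(C)(C)C1)N2[C@H](Cc3ccccc3)COC2=O | intermediate (not isolated)
17 | (4R)-4-benzyl-3-[(2R,3S)-3-hydroxy-2-{3-[(1S)-1,3,3-trimethylcyclohexyl]prop-2-yn-1-yl}pent-4-enoyl]-1,3-oxazolidin-2-one | O=C(N2[C@H](Cc3ccccc3)COC2=O)[C@H](CC#C[C@@]1(C)CCCC(C)(C)C1)[C@@H](O)C=C | intermediate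
18 | tert-butyldimethylsilyl ether of 17 | O=C(N2[C@H](Cc3ccccc3)COC2=O)[C@H](CC#C[C@@]1(C)CCCC(C)(C)C1)[C@@H](O[Si](C)(C)C(C)(C)C)C=C | intermediate
19 | (2R,3S)-3-(tert-butyldimethylsilyloxy)-2-{3-[(1S)-1,3,3-trimethylcyclohexyl]prop-2-yn-1-yl}pent-4-eneperoxoic acid | OOC(=O)[C@H](CC#C[C@@]1(C)CCCC(C)(C)C1)[C@@H](O[Si](C)(C)C(C)(C)C)C=C | intermediate (not isolated)
20 | (2R,3S)-3-(tert-butyldimethylsilyloxy)-2-{3-[(1S)-1,3,3-trimethylcyclohexyl]prop-2-yn-1-yl}pent-4-enoic acid | OC(=O)[C@H](CC#C[C@@]1(C)CCCC(C)(C)C1)[C@@H](O[Si](C)(C)C(C)(C)C)C=C | intermediate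
21 | 2-(trimethylsilyl)ethyl ester of 20 (open-chain 1,6-enyne) | C[Si](C)(C)CCOC(=O)[C@H](CC#C[C@@]1(C)CCCC(C)(C)C1)[C@@H](O[Si](C)(C)C(C)(C)C)C=C | intermediate
22 | 2-(trimethylsilyl)ethyl (1R,2S)-2-(tert-butyldimethylsilyloxy)-4-{1-[(1S)-1,3,3-trimethylcyclohexyl]ethenyl}cyclopent-3-ene-1-carboxylate | C=C([C@@]1(C)CCCC(C)(C)C1)C2=C[C@H](O[Si](C)(C)C(C)(C)C)[C@H](C(=O)OCC[Si](C)(C)C)C2 | intermediate (not isolated)
23 | 2-(trimethylsilyl)ethyl (1S,2R,7R,7aR)-1-(tert-butyldimethylsilyloxy)-7-formyl-4-[(1S)-1,3,3-trimethylcyclohexyl]-2,3,5,6,7,7a-hexahydro-1H-indene-2-carboxylate | O=C[C@@H]1CCC([C@@]2(C)CCCC(C)(C)C2)=C2C[C@@H](C(=O)OCC[Si](C)(C)C)[C@@H](O[Si](C)(C)C(C)(C)C)[C@@H]21 | intermediate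
24 | (7S) epimer of 23, formyl trans to C1 | O=C[C@H]1CCC([C@@]2(C)CCCC(C)(C)C2)=C2C[C@@H](C(=O)OCC[Si](C)(C)C)[C@@H](O[Si](C)(C)C(C)(C)C)[C@@H]21 | intermediate
25 | 2-(trimethylsilyl)ethyl (1S,2R,7S,7aR)-1-(tert-butyldimethylsilyloxy)-7-(hydroxymethyl)-4-[(1S)-1,3,3-trimethylcyclohexyl]-2,3,5,6,7,7a-hexahydro-1H-indene-2-carboxylate | OC[C@H]1CCC([C@@]2(C)CCCC(C)(C)C2)=C2C[C@@H](C(=O)OCC[Si](C)(C)C)[C@@H](O[Si](C)(C)C(C)(C)C)[C@@H]21 | intermediate
26 | butyric anhydride | CCCC(=O)OC(=O)CCC | starting material
27 | butanoate of 25 | CCCC(=O)OC[C@H]1CCC([C@@]2(C)CCCC(C)(C)C2)=C2C[C@@H](C(=O)OCC[Si](C)(C)C)[C@@H](O[Si](C)(C)C(C)(C)C)[C@@H]21 | intermediate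
28 | (1S,2R,7S,7aR)-7-(butanoyloxymethyl)-1-hydroxy-4-[(1S)-1,3,3-trimethylcyclohexyl]-2,3,5,6,7,7a-hexahydro-1H-indene-2-carboxylic acid | CCCC(=O)OC[C@H]1CCC([C@@]2(C)CCCC(C)(C)C2)=C2C[C@@H](C(=O)O)[C@@H](O)[C@@H]21 | intermediate
29 | target | CCCC(=O)OC[C@H]1CCC([C@@]2(C)CCCC(C)(C)C2)=C2C[C@H]3C(=O)O[C@H]3[C@@H]21 | target

**Step count and risks**
Total: 17 steps. Longest linear sequence: 17 steps (1 or 2 to 29; the route is fully linear).

Most likely to fail, riskiest first:

Step 12. The ruthenium carbene may fail to engage, or to leave, the alkyne carbon flanked by the quaternary centre, so that ethylene cross-metathesis at the vinyl group, oligomerisation or catalyst decay outrun ring closure; in the second stage the crowded diene may add acrolein slowly or with eroded regiocontrol. The fallback sets out from enyne 21. PtCl2 (cat.) in toluene at 80 °C should isomerise the 1,6-enyne by the known platinum-catalysed skeletal rearrangement (alkene attack on the metal-bound alkyne, cyclopropyl carbene, single C–C cleavage). This gives the same 1-vinylcyclopentene 22 without any olefin having to turn over a carbene at the hindered carbon. Diene 22 is then isolated and treated with acrolein and Me2AlCl in CH2Cl2 at −78 °C, which returns to the route at 23. No compound outside the list is made (no new compound, F0).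

Step 3. The tertiary carbocation formed after the first methyl transfer may lose a proton to ring alkenes, or be intercepted by the iodoalkene, faster than titanium delivers the second methyl group. The fallback sets out from ketone 5. MeMgBr with CeCl3 (THF, −78 °C) should give the tertiary alcohol (1RS,3S)-3-(1-iodoethenyl)-1,3-dimethylcyclohexan-1-ol F1. HCl in CH2Cl2 at 0 °C converts it into the tertiary chloride (1S,3RS)-3-chloro-1-(1-iodoethenyl)-1,3-dimethylcyclohexane F2. Me3Al in CH2Cl2 at −78 °C then methylates this chloride by ionisation and methyl transfer within the ion pair, at a temperature where elimination is slow, and rejoins the route at 6.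

Step 16. The hindered secondary TBS ether may need a fluoride exposure long enough for cleavage or migration of the butyrate and base-induced β-elimination across C1–C2 to compete. The fallback sets out from alcohol 25, before any butyrate is present. HF·pyridine (THF/pyridine, 0 °C → rt) removes the TBS ether under acidic conditions to give the diol ester 2-(trimethylsilyl)ethyl (1S,2R,7S,7aR)-1-hydroxy-7-(hydroxymethyl)-4-[(1S)-1,3,3-trimethylcyclohexyl]-2,3,5,6,7,7a-hexahydro-1H-indene-2-carboxylate F3. The primary hydroxyl is acylated selectively with 26 (2,4,6-collidine, DMAP cat., −40 °C) to give 2-(trimethylsilyl)ethyl (1S,2R,7S,7aR)-7-(butanoyloxymethyl)-1-hydroxy-4-[(1S)-1,3,3-trimethylcyclohexyl]-2,3,5,6,7,7a-hexahydro-1H-indene-2-carboxylate F4. The remaining ester is then cleaved quickly with TASF, (Me2N)3S+ Me3SiF2−, in DMF at 0 °C, returning to the route at 28.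

**Further compounds**
F0 | step 12 | none | none
F1 | step 3 | (1RS,3S)-3-(1-iodoethenyl)-1,3-dimethylcyclohexan-1-ol | C=C(I)[C@@]1(C)CCCC(C)(O)C1
F2 | step 3 | (1S,3RS)-3-chloro-1-(1-iodoethenyl)-1,3-dimethylcyclohexane | C=C(I)[C@@]1(C)CCCC(C)(Cl)C1
F3 | step 16 | 2-(trimethylsilyl)ethyl (1S,2R,7S,7aR)-1-hydroxy-7-(hydroxymethyl)-4-[(1S)-1,3,3-trimethylcyclohexyl]-2,3,5,6,7,7a-hexahydro-1H-indene-2-carboxylate | OC[C@H]1CCC([C@@]2(C)CCCC(C)(C)C2)=C2C[C@@H](C(=O)OCC[Si](C)(C)C)[C@@H](O)[C@@H]21
F4 | step 16 | 2-(trimethylsilyl)ethyl (1S,2R,7S,7aR)-7-(butanoyloxymethyl)-1-hydroxy-4-[(1S)-1,3,3-trimethylcyclohexyl]-2,3,5,6,7,7a-hexahydro-1H-indene-2-carboxylate | CCCC(=O)OC[C@H]1CCC([C@@]2(C)CCCC(C)(C)C2)=C2C[C@@H](C(=O)OCC[Si](C)(C)C)[C@@H](O)[C@@H]21
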